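The heterocyclic ring is disconnected at N2–C3 and C1–C8a, which excises C1(CH3)=N2 as acetonitrile. The precursor is an acyclic (R)-1-arylpropan-2-ol already carrying the MOM-protected naphthyl group. After triflation, acetonitrile displaces the secondary triflate with inversion (N2–C3, sets 3S). The nitrilium ion so formed is trapped by the arene (C1–C8a), so nitrogen, C1, its methyl group and the whole dihydropyridine ring arrive in one operation. The step exploits the local symmetry of the 3,5-dimethoxy-4-aryl benzene ring: the future C5 and C8a are equivalent, and each lies ortho to one and para to the other methoxy group. The carbinol centre comes from (R)-propylene oxide, the biaryl bond from a Suzuki–Miyaura coupling.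

Key step: step 8

Assumption: the SMILES defines only C3. The 7,6′ biaryl axis bears no descriptor, so its configuration is not controlled and the product is taken as drawn, whatever the rotamer population about that axis.

Step 1
Reactants: 1 2-methoxy-4-methylbenzoic acid
Product: 3 N,N-diethyl-2-methoxy-4-methylbenzamide, via acid chloride 2 (not isolated)
Conditions: SOCl2, cat. DMF, toluene, 70 °C; concentrate; Et2NH (3 equiv), CH2Cl2, 0 °C → rt
Reagents that add atoms: diethylamine, CCNCC; thionyl chloride, O=S(Cl)Cl (chlorine of 2 only)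
Why: Acid chloride formation followed by aminolysis is routine, and the tertiary diethylamide it gives is both the directing group for step 2 and the internal acyl donor for step 3.

Step 2
Reactants: 3 N,N-diethyl-2-methoxy-4-methylbenzamide; 4 allyl bromide
Product: 7 2-allyl-N,N-diethyl-6-methoxy-4-methylbenzamide, via aryllithium 5 (not isolated), via arylmagnesium bromide 6 (not isolated)
Conditions: s-BuLi, TMEDA, THF, −78 °C; MgBr2·OEt2, −78 → 0 °C; allyl bromide, 0 °C → rt
Reagents that add atoms: s-BuLi, [Li]C(C)CC (lithium of 5 only); MgBr2·OEt2, Br[Mg]Br (MgBr of 6 only)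
Why: Directed ortho-metalation takes place at C6, the only free position next to the amide, and transmetalation to magnesium tempers the carbanion so that it is allylated by allyl bromide instead of attacking a second amide.

Step 3
Reactants: 7 2-allyl-N,N-diethyl-6-methoxy-4-methylbenzamide
Product: 8 8-methoxy-6-methylnaphthalen-1-ol
Conditions: LiN(i-Pr)2 (2.5 equiv), THF, −78 °C → rt; then 1 M HCl
Reagents that add atoms: none
Why: In this anionic ring annulation of an o-allylbenzamide the base removes the doubly activated benzylic-allylic proton, the terminal carbon of the allyl anion acylates on the neighbouring amide to close a six-membered ring with loss of diethylamide, and the resulting dienone tautomerises to the 1-naphthol.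

Step 4
Reactants: 8 8-methoxy-6-methylnaphthalen-1-ol
Product: 9 8-methoxy-1-(methoxymethoxy)-6-methylnaphthalene
Conditions: NaH, DMF, 0 °C; MOMCl, 0 °C → rt
Reagents that add atoms: chloromethyl methyl ether (MOMCl), COCCl
Why: Williamson-type O-alkylation of the sodium naphtholate installs an acetal that masks the acidic OH, survives organolithium and palladium chemistry, and directs the next metalation.

Step 5
Reactants: 10 1-bromo-3,5-dimethoxybenzene; 11 (R)-propylene oxide
Product: 13 (R)-1-(3,5-dimethoxyphenyl)propan-2-ol, via Grignard reagent 12 (not isolated)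
Conditions: Mg, THF, reflux; CuI (10 mol %), −30 °C; (R)-propylene oxide, −30 → 0 °C; aq. NH4Cl
Reagents that add atoms: magnesium, [Mg] (in 12 only)
Why: The copper-catalysed opening of a terminal epoxide by an aryl Grignard reagent is an SN2 attack at the unsubstituted CH2, so the stereocentre of (R)-propylene oxide is not touched and reappears as the (R)-carbinol.

Step 6
Reactants: 13 (R)-1-(3,5-dimethoxyphenyl)propan-2-ol
Product: 15 (R)-1-(4-iodo-3,5-dimethoxyphenyl)propan-2-ol, via dilithio species 14 (not isolated)
Conditions: n-BuLi (2.3 equiv), THF, 0 °C → rt; I2, −78 °C → rt; H2O, aq. Na2S2O3 wash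
Reagents that add atoms: iodine, II; n-BuLi, [Li]CCCC (lithium of 14 only)
Why: Directed ortho-metalation of the lithium alkoxide should occur at C4, the most acidic position because it is flanked by both methoxy groups, and iodinolysis of the aryllithium fixes the halogen there without touching the carbinol centre.

Step 7
Reactants: 9 8-methoxy-1-(methoxymethoxy)-6-methylnaphthalene; 15 (R)-1-(4-iodo-3,5-dimethoxyphenyl)propan-2-ol
Product: 18 (R)-1-{3,5-dimethoxy-4-[8-methoxy-1-(methoxymethoxy)-6-methylnaphthalen-2-yl]phenyl}propan-2-ol, via 2-lithionaphthalene 16 (not isolated), via lithium triisopropyl borate 17 (not isolated)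
Conditions: 9, n-BuLi, TMEDA, THF, 0 °C; B(Oi-Pr)3, −78 °C → rt; then 15, Pd(OAc)2 (3 mol %), SPhos (6 mol %), aq. K3PO4, THF, 65 °C
Reagents that add atoms: n-BuLi, [Li]CCCC (lithium of 16 and 17 only); triisopropyl borate, CC(C)OB(OC(C)C)OC(C)C (in 17 only)
Why: The MOM group directs lithiation to C2 (the peri position is blocked and C7 is crowded by the methyl group), the borate formed in situ enters a Suzuki–Miyaura coupling, and the bulky electron-rich ligand SPhos is suited to biaryls with three ortho substituents while the free alcohol is tolerated.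

Step 8
Reactants: 18 (R)-1-{3,5-dimethoxy-4-[8-methoxy-1-(methoxymethoxy)-6-methylnaphthalen-2-yl]phenyl}propan-2-ol; 19 acetonitrile
Product: 22 (S)-6,8-dimethoxy-7-[8-methoxy-1-(methoxymethoxy)-6-methylnaphthalen-2-yl]-1,3-dimethyl-3,4-dihydroisoquinoline, via secondary triflate 20 (not isolated), via nitrilium triflate 21 (not isolated)
Conditions: Tf2O (1.1 equiv), 2,6-di-tert-butyl-4-methylpyridine (2.5 equiv), CH2Cl2, −78 °C; then MeCN (large excess, cosolvent, high dilution), −40 °C → rt; aq. NaHCO3
Reagents that add atoms: trifluoromethanesulfonic anhydride (Tf2O), O=S(=O)(OS(=O)(=O)C(F)(F)F)C(F)(F)F (triflyl group of 20 and triflate of 21 only)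
Why: Tf2O converts the carbinol into secondary triflate 20, acetonitrile displaces it from the rear (SN2 N-alkylation of a nitrile, the first half of a Ritter reaction) to form N2–C3, and the sp carbon of N-alkylnitrilium ion 21 is then attacked by the adjacent arene position (the second half of a Bischler–Napieralski reaction) to form C1–C8a, proton loss restoring aromaticity. The closest known reaction type is the Tf2O-promoted tandem Ritter/Friedel–Crafts annulation of 2-arylethanols with nitriles to 3,4-dihydroisoquinolines, together with the alkylation of nitriles by secondary alkyl triflates. The single new ring closes in the 6-endo-dig mode at the nitrilium carbon. C3 is set by the substrate alone: one inversion turns the (R)-carbinol carbon into (S)-C3, and the retentive leak through a phenonium ion, like a hydride shift to a benzylic cation, is disfavoured because both methoxy groups are meta to the ipso carbon and to the benzylic position and the naphthyl group is twisted out of conjugation. Site selectivity is secured by the substrate because the two free positions of the 3,5-dimethoxy-4-arylphenyl ring are constitutionally equivalent and each is activated by an ortho and a para methoxy group, so that six-ring closure should outrun any intermolecular attack of the naphthalene. The hindered, non-nucleophilic base takes up TfOH without displacing the triflate, which keeps the MOM acetal intact, while the product stays protonated and so is shielded from N-alkylation.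

Step 9
Reactants: 22 (S)-6,8-dimethoxy-7-[8-methoxy-1-(methoxymethoxy)-6-methylnaphthalen-2-yl]-1,3-dimethyl-3,4-dihydroisoquinoline
Product: 23 (S)-2-(6,8-dimethoxy-1,3-dimethyl-3,4-dihydroisoquinolin-7-yl)-8-methoxy-6-methylnaphthalen-1-ol
Conditions: HCl (1.25 M in MeOH), rt → 40 °C; then aq. NaHCO3
Reagents that add atoms: none
Why: Acid-catalysed acetal exchange with methanol removes the MOM group, while the imine is merely protonated, the aryl methyl ethers are inert to dilute acid and C3 has no pathway for epimerisation.

Compound list
1 | 2-methoxy-4-methylbenzoic acid | COc1cc(C)ccc1C(=O)O | starting material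
2 | 2-methoxy-4-methylbenzoyl chloride | COc1cc(C)ccc1C(=O)Cl | intermediate
3 | N,N-diethyl-2-methoxy-4-methylbenzamide | CCN(CC)C(=O)c1ccc(C)cc1OC | intermediate
4 | allyl bromide | C=CCBr | starting material
5 | 6-lithio-N,N-diethyl-2-methoxy-4-methylbenzamide | CCN(CC)C(=O)c1c([Li])cc(C)cc1OC | intermediate
6 | 2-(diethylcarbamoyl)-3-methoxy-5-methylphenylmagnesium bromide | CCN(CC)C(=O)c1c([Mg]Br)cc(C)cc1OC | intermediate
7 | 2-allyl-N,N-diethyl-6-methoxy-4-methylbenzamide | C=CCc1cc(C)cc(OC)c1C(=O)N(CC)CC | intermediate
8 | 8-methoxy-6-methylnaphthalen-1-ol | COc1cc(C)cc2cccc(O)c12 | intermediate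
9 | 8-methoxy-1-(methoxymethoxy)-6-methylnaphthalene | COCOc1cccc2cc(C)cc(OC)c12 | intermediate
10 | 1-bromo-3,5-dimethoxybenzene | COc1cc(Br)cc(OC)c1 | starting material
11 | (R)-propylene oxide | C[C@@H]1CO1 | starting material
12 | 3,5-dimethoxyphenylmagnesium bromide | COc1cc([Mg]Br)cc(OC)c1 | intermediate
13 | (R)-1-(3,5-dimethoxyphenyl)propan-2-ol | C[C@@H](O)Cc1cc(OC)cc(OC)c1 | intermediate
14 | lithium (R)-1-(4-lithio-3,5-dimethoxyphenyl)propan-2-olate | C[C@@H](O[Li])Cc1cc(OC)c([Li])c(OC)c1 | intermediate
15 | (R)-1-(4-iodo-3,5-dimethoxyphenyl)propan-2-ol | C[C@@H](O)Cc1cc(OC)c(I)c(OC)c1 | intermediate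
16 | 2-lithio-8-methoxy-1-(methoxymethoxy)-6-methylnaphthalene | COCOc1c([Li])ccc2cc(C)cc(OC)c12 | intermediate
17 | lithium triisopropoxy[8-methoxy-1-(methoxymethoxy)-6-methylnaphthalen-2-yl]borate | [Li+].COCOc1c(ccc2cc(C)cc(OC)c12)[B-](OC(C)C)(OC(C)C)OC(C)C | intermediate
18 | (R)-1-{3,5-dimethoxy-4-[8-methoxy-1-(methoxymethoxy)-6-methylnaphthalen-2-yl]phenyl}propan-2-ol | C[C@@H](O)Cc1cc(OC)c(c(OC)c1)-c1ccc2cc(C)cc(OC)c2c1OCOC | intermediate
19 | acetonitrile | CC#N | starting material
20 | (R)-configured secondary triflate of 18 | C[C@@H](OS(=O)(=O)C(F)(F)F)Cc1cc(OC)c(c(OC)c1)-c1ccc2cc(C)cc(OC)c2c1OCOC | intermediate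
21 | (S)-N-(1-arylpropan-2-yl)acetonitrilium triflate | CC#[N+][C@@H](C)Cc1cc(OC)c(c(OC)c1)-c1ccc2cc(C)cc(OC)c2c1OCOC.[O-]S(=O)(=O)C(F)(F)F | intermediate
22 | (S)-6,8-dimethoxy-7-[8-methoxy-1-(methoxymethoxy)-6-methylnaphthalen-2-yl]-1,3-dimethyl-3,4-dihydroisoquinoline | COc1cc2c(c(OC)c1-c1ccc3cc(C)cc(OC)c3c1OCOC)C(C)=N[C@@H](C)C2 | intermediate
23 | (S)-2-(6,8-dimethoxy-1,3-dimethyl-3,4-dihydroisoquinolin-7-yl)-8-methoxy-6-methylnaphthalen-1-ol | COc1cc2c(c(OC)c1-c1ccc3cc(C)cc(OC)c3c1O)C(C)=N[C@@H](C)C2 | target

Total step count: 9. Longest linear sequence: 7 steps (steps 1, 2, 3, 4, 7, 8, 9).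

Steps most likely to fail

Step 8. Three things may go wrong:
- Stereochemical fidelity may be lost through ionisation of the triflate or aryl participation.
- The triflate may undergo β-elimination towards the conjugated propenylarene.
- The MOM group may be lost prematurely.

The fallback separates the two bond formations and sets out from 18. Mitsunobu displacement with diphenylphosphoryl azide (PPh3, DIAD, THF, 0 °C) should give, with inversion, the (S)-azide F1. Staudinger reduction (PPh3, THF/H2O) should give the (S)-amine F2, and acetylation (Ac2O, Et3N, CH2Cl2) the (S)-acetamide F3. Bischler–Napieralski cyclodehydration (Tf2O, 2-chloropyridine, CH2Cl2, −78 °C → rt) then closes C1–C8a, and the sequence comes back to the route at 22.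

Step 7. The ortho-alkoxy borate may protodeboronate, and transmetalation may be slow at a palladium centre flanked by two methoxy groups. The fallback reverses the polarity of the partners and sets out from 9 and 13.
- Lithiation of 9 (through 16) and quenching with I2 should give the 2-iodonaphthalene F4.
- The dilithio species 14, made from 13 as in step 6, is transmetalated with ZnCl2 to the arylzinc chloride F5.

Negishi coupling of F4 and F5 (Pd2(dba)3, RuPhos, THF, 70 °C), followed by aqueous work-up, comes back to the route at 18 and bypasses 15.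

Step 6. The alkoxide may divert metalation to the position next to the side chain, and metalation of an aggregated dianion may be incomplete. The fallback removes the alkoxide from the substrate and sets out from 13. Silylation (TBSCl, imidazole, DMF) should give the TBS ether F6. n-BuLi (THF, 0 °C) then has only the two methoxy groups as directors and should give the aryllithium F7. I2 converts this into the iodo TBS ether F8, and Bu4NF (THF, rt) comes back to the route at 15.

Further compounds
F1 | step 8 | (S)-2-azido-1-{3,5-dimethoxy-4-[8-methoxy-1-(methoxymethoxy)-6-methylnaphthalen-2-yl]phenyl}propane | C[C@H](N=[N+]=[N-])Cc1cc(OC)c(c(OC)c1)-c1ccc2cc(C)cc(OC)c2c1OCOC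
F2 | step 8 | (S)-1-{3,5-dimethoxy-4-[8-methoxy-1-(methoxymethoxy)-6-methylnaphthalen-2-yl]phenyl}propan-2-amine | C[C@H](N)Cc1cc(OC)c(c(OC)c1)-c1ccc2cc(C)cc(OC)c2c1OCOC
F3 | step 8 | (S)-N-(1-{3,5-dimethoxy-4-[8-methoxy-1-(methoxymethoxy)-6-methylnaphthalen-2-yl]phenyl}propan-2-yl)acetamide | C[C@H](NC(C)=O)Cc1cc(OC)c(c(OC)c1)-c1ccc2cc(C)cc(OC)c2c1OCOC
F4 | step 7 | 2-iodo-8-methoxy-1-(methoxymethoxy)-6-methylnaphthalene | COCOc1c(I)ccc2cc(C)cc(OC)c12
F5 | step 7 | {4-[(R)-2-(lithiooxy)propyl]-2,6-dimethoxyphenyl}zinc chloride | C[C@@H](O[Li])Cc1cc(OC)c([Zn]Cl)c(OC)c1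
F6 | step 6 | (R)-tert-butyl{[1-(3,5-dimethoxyphenyl)propan-2-yl]oxy}dimethylsilane | C[C@@H](O[Si](C)(C)C(C)(C)C)Cc1cc(OC)cc(OC)c1
F7 | step 6 | 4-lithio derivative of the TBS ether | C[C@@H](O[Si](C)(C)C(C)(C)C)Cc1cc(OC)c([Li])c(OC)c1
F8 | step 6 | (R)-tert-butyl{[1-(4-iodo-3,5-dimethoxyphenyl)propan-2-yl]oxy}dimethylsilane | C[C@@H](O[Si](C)(C)C(C)(C)C)Cc1cc(OC)c(I)c(OC)c1
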